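**Plan**

- Retrosynthesis: the three O–benzyl bonds are cut first, then both C3''–CH3 bonds (back to an aryl lactone), then O1–C2 of ring C (back to a 2'-hydroxychalcone), then the chalcone Cα=Cβ bond (acetophenone plus aldehyde), and last the aryl–acetyl bond on a coumarin.
- Enabling feature: C3'' of the side chain can be joined to O5 in a six-membered lactone (O5, C3'', C2'', C1'', C6, C5). This ring masks O5, holds C3'' at the ester oxidation level, and leaves the acetyl carbon with only one free ortho hydroxyl.
- Forward order: the lactone ring is present from the start as the pyranone ring of 5,7-dihydroxycoumarin. Ring A is acetylated, the coumarin alkene is saturated, ring B is joined by condensation, ring C is closed oxidatively, the bridge is opened by double methyl addition, and the benzyl ethers are removed.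
- Stereochemistry: the target has no stereocentre. Only the E geometry of the chalcone arises, and it is consumed when ring C closes.

Key step: step 7

Remark on numbering: coumarin (chroman-2-one) numbering is used for compounds 1, 3, 4, 5 and 8. Flavone numbering (ring B primed, side chain C1''–C3'') is used from compound 9 onward.

**Route**

Step 1
Reactants: 1 5,7-dihydroxycoumarin; 2 acetyl chloride
Product: 3 8-acetyl-5,7-dihydroxycoumarin
Conditions: AcCl (1.2 equiv), AlCl3 (4 equiv), PhNO2, 70 °C; then ice/aq. HCl
Reagents that add atoms: acetyl chloride (compound 2), CC(=O)Cl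
Why: Friedel–Crafts C-acylation of 5,7-dihydroxycoumarins is known from the 4-alkyl series to favour C8, between the 7-hydroxyl and the ring oxygen, and the minor 6-acyl isomer should be removable by crystallisation or chromatography.

Step 2
Reactants: 3 8-acetyl-5,7-dihydroxycoumarin
Product: 4 8-acetyl-5,7-dihydroxychroman-2-one
Conditions: H2 (3 atm), 10% Pd/C, THF–EtOAc, 40 °C
Reagents that add atoms: none
Why: catalytic hydrogenation of the coumarin C3=C4 bond to the dihydrocoumarin is standard, and the chelated, doubly oxygen-donated aryl ketone should resist reduction in a neutral medium.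

Step 3
Reactants: 4 8-acetyl-5,7-dihydroxychroman-2-one
Product: 5 8-acetyl-5-benzyloxy-7-hydroxychroman-2-one
Conditions: BnBr (1.05 equiv), K2CO3 (1.1 equiv), dry acetone, 45 °C
Reagents that add atoms: benzyl bromide, BrCc1ccccc1
Why: Williamson etherification should take the more acidic, non-chelated 5-hydroxyl para to the ketone, as in the 4-O-monoalkylation of 2,4-dihydroxyacetophenones, while the 7-hydroxyl stays locked in its hydrogen bond to the acetyl oxygen and anhydrous carbonate leaves the lactone closed.

Step 4
Reactants: 6 2,4-dihydroxybenzaldehyde
Product: 7 2,4-bis(benzyloxy)benzaldehyde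
Conditions: BnBr (2.3 equiv), K2CO3 (2.5 equiv), DMF, 60 °C
Reagents that add atoms: benzyl bromide, BrCc1ccccc1
Why: exhaustive Williamson etherification of both phenols with excess halide and base is routine for this aldehyde.

Step 5
Reactants: 5 8-acetyl-5-benzyloxy-7-hydroxychroman-2-one; 7 2,4-bis(benzyloxy)benzaldehyde
Product: 8 5-benzyloxy-8-{(2E)-3-[2,4-bis(benzyloxy)phenyl]prop-2-enoyl}-7-hydroxychroman-2-one (the lactone-bearing chalcone)
Conditions: BF3·OEt2 (0.5 equiv), dry 1,4-dioxane, rt; then cold water
Reagents that add atoms: none
Why: the Lewis acid variant of the Claisen–Schmidt condensation, developed for base-sensitive esters, should let the boron-bound enol add to the activated aldehyde and the electron-rich benzylic carbinol dehydrate to the E enone with no hydroxide or alkoxide present to open the aryl lactone.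

Step 6
Reactants: 8 the lactone-bearing chalcone
Product: 10 lactone-bridged flavone (7-benzyloxy-2-[2,4-bis(benzyloxy)phenyl]-4H-chromen-4-one tied from O5 to C6 by a –C(=O)CH2CH2– lactone), via lactone-bridged flavanone 9 (not isolated)
Conditions: I2 (10 mol%), DMSO, 120 °C
Reagents that add atoms: none
Why: in the iodine–DMSO oxidative cyclisation of 2'-hydroxychalcones the only free ortho hydroxyl should close ring C by 6-endo oxa-Michael addition to flavanone 9, which is iodinated alpha to the ketone and loses HI to give the flavone while DMSO regenerates iodine, and because the other ortho oxygen is tied up in the lactone only the 6-substituted series can form.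

Step 7
Reactants: 10 lactone-bridged flavone; 11 methylmagnesium bromide
Product: 13 7-benzyloxy-2-[2,4-bis(benzyloxy)phenyl]-5-hydroxy-6-(3-hydroxy-3-methylbutyl)-4H-chromen-4-one, via ring-opened methyl ketone 12 (not isolated)
Conditions: MeMgBr (2.5 equiv), THF, −78 → −10 °C; then sat. aq. NH4Cl
Reagents that add atoms: methylmagnesium bromide (compound 11), C[Mg]Br
Why: The first equivalent of MeMgBr attacks the aryl lactone carbonyl C3'', and the tetrahedral magnesium hemiketalate collapses by expelling the C5 aryloxide, which opens the bridge to methyl ketone 12 as a magnesium 5-phenoxide chelated to O4; the second equivalent then adds to this ketone, and NH4Cl work-up frees the tertiary carbinol and the 5-hydroxyl. The closest known reaction is the double Grignard addition to 3,4-dihydrocoumarins, which delivers 2-(3-hydroxy-3-methylbutyl)phenols. No ring closes and no stereocentre is formed, both new bonds being C3''–CH3 bonds. The selectivity needed is attack at the lactone carbonyl in preference to 1,2-addition at C4 or conjugate addition at C2 of the pyranone. It should be secured because an aryl ester is far more electrophilic than the vinylogous-ester carbonyl C4, because the 5-phenoxide released in the first addition feeds more electron density into C4=O through its chelate, and because C2 is fully substituted by ring B. Low temperature and a small excess of reagent should keep the chromone untouched, and the basic medium excludes acid-catalysed chroman formation from the new tertiary alcohol.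

Step 8
Reactants: 13 7-benzyloxy-2-[2,4-bis(benzyloxy)phenyl]-5-hydroxy-6-(3-hydroxy-3-methylbutyl)-4H-chromen-4-one
Product: 14 2-(2,4-dihydroxyphenyl)-5,7-dihydroxy-6-(3-hydroxy-3-methylbutyl)-4H-chromen-4-one (CNP0205133.0)
Conditions: H2 (1 atm), 10% Pd/C, EtOAc–MeOH, rt, stopped after three equivalents of H2
Reagents that add atoms: none
Why: hydrogenolysis of aryl benzyl ethers over palladium on carbon is much faster than reduction of the flavone C2=C3 bond, and the neutral medium should keep the tertiary alcohol from cyclising onto a neighbouring phenol.

**Compound list**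

1 | 5,7-dihydroxycoumarin | O=c1ccc2c(O)cc(O)cc2o1 | starting material
2 | acetyl chloride | CC(=O)Cl | starting material
3 | 8-acetyl-5,7-dihydroxycoumarin | CC(=O)c1c(O)cc(O)c2ccc(=O)oc12 | intermediate
4 | 8-acetyl-5,7-dihydroxychroman-2-one | CC(=O)c1c(O)cc(O)c2CCC(=O)Oc12 | intermediate
5 | 8-acetyl-5-benzyloxy-7-hydroxychroman-2-one | CC(=O)c1c(O)cc(OCc2ccccc2)c2CCC(=O)Oc12 | intermediate
6 | 2,4-dihydroxybenzaldehyde | O=Cc1ccc(O)cc1O | starting material
7 | 2,4-bis(benzyloxy)benzaldehyde | O=Cc1ccc(OCc2ccccc2)cc1OCc1ccccc1 | intermediate
8 | 5-benzyloxy-8-{(2E)-3-[2,4-bis(benzyloxy)phenyl]prop-2-enoyl}-7-hydroxychroman-2-one | O=C(/C=C/c1ccc(OCc2ccccc2)cc1OCc1ccccc1)c1c(O)cc(OCc2ccccc2)c2CCC(=O)Oc12 | intermediate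
9 | racemic lactone-bridged flavanone (7-benzyloxy-2-[2,4-bis(benzyloxy)phenyl]-2,3-dihydro-4H-chromen-4-one with O5 joined to C6 by –C(=O)CH2CH2–) | O=C1CC(c2ccc(OCc3ccccc3)cc2OCc2ccccc2)Oc2cc(OCc3ccccc3)c3CCC(=O)Oc3c21 | intermediate
10 | lactone-bridged flavone (7-benzyloxy-2-[2,4-bis(benzyloxy)phenyl]-4H-chromen-4-one with O5 joined to C6 by –C(=O)CH2CH2–) | O=C1CCc2c(O1)c1c(=O)cc(-c3ccc(OCc4ccccc4)cc3OCc3ccccc3)oc1cc2OCc1ccccc1 | intermediate
11 | methylmagnesium bromide | C[Mg]Br | starting material
12 | 7-benzyloxy-2-[2,4-bis(benzyloxy)phenyl]-5-hydroxy-6-(3-oxobutyl)-4H-chromen-4-one | CC(=O)CCc1c(OCc2ccccc2)cc2oc(-c3ccc(OCc4ccccc4)cc3OCc3ccccc3)cc(=O)c2c1O | intermediate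
13 | 7-benzyloxy-2-[2,4-bis(benzyloxy)phenyl]-5-hydroxy-6-(3-hydroxy-3-methylbutyl)-4H-chromen-4-one | CC(C)(O)CCc1c(OCc2ccccc2)cc2oc(-c3ccc(OCc4ccccc4)cc3OCc3ccccc3)cc(=O)c2c1O | intermediate
14 | 2-(2,4-dihydroxyphenyl)-5,7-dihydroxy-6-(3-hydroxy-3-methylbutyl)-4H-chromen-4-one | CC(C)(O)CCc1c(O)cc2oc(-c3ccc(O)cc3O)cc(=O)c2c1O | target

**Step count and risks**

Total step count: 8. Longest linear sequence: 7 steps (steps 1, 2, 3, 5, 6, 7, 8); step 4 prepares the ring B aldehyde in a side branch.

Steps most likely to fail:

Step 7. Once the lactone is consumed, the methyl nucleophile may add to the chromone C4 carbonyl, or the sequence may stall at the ketone through enolisation. The fallback delivers the two methyl groups in separate, isolated stages. It sets out from 10. Aminolysis with MeNH(OMe)·HCl and AlMe3 in CH2Cl2 (0 °C to rt) should open the bridge to 3-{7-benzyloxy-2-[2,4-bis(benzyloxy)phenyl]-5-hydroxy-4-oxo-4H-chromen-6-yl}-N-methoxy-N-methylpropanamide F1, whose 5-hydroxyl is already free. MeMgBr (2.2 equiv, the first consumed by the phenol) in THF at −40 °C should stop at ketone 12, now isolated and purified, because the chelated tetrahedral intermediate does not collapse before work-up. A single further addition of MeMgBr to the preformed magnesium 5-phenoxide of 12 at −78 °C should give the carbinol, and the route is rejoined at 13. In each organometallic stage the chelated chromone then faces only one, clearly more reactive, electrophile.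

Step 5. The Lewis acid may cleave the benzyl ether ortho to the aldehyde, or tie up the chelated ketone as an unreactive boron complex so that the condensation stalls. The fallback is a directed aldol addition under kinetic control followed by a separate dehydration. It sets out from 5. LiN(SiMe3)2 (2.2 equiv) in THF at −78 °C should form the phenoxide–enolate dianion at the acetyl group, which is far more acidic than the lactone CH2. Aldehyde 7 should then add to give racemic 5-benzyloxy-8-{3-[2,4-bis(benzyloxy)phenyl]-3-hydroxypropanoyl}-7-hydroxychroman-2-one F2; the lactone carbonyl lies in the ring plane out of reach of the enolate carbon and is slow to react intermolecularly at this temperature. Catalytic p-TsOH in toluene at 50 °C should dehydrate the electron-rich benzylic alcohol, and the route is rejoined at chalcone 8.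

Step 6. Iodine may substitute the electron-rich free position of ring A, or the HI formed may strip a benzyl ether at 120 °C. The fallback is an iodine-free closure and dehydrogenation in two separate operations. It sets out from 8. NaOAc in AcOH at 90 °C should isomerise the chalcone to flavanone 9, this time isolated. DDQ in 1,4-dioxane at reflux should dehydrogenate it, and the route is rejoined at 10. This detour creates no compound beyond those already listed (F0).

**Further compounds**

F1 | step 7 | 3-{7-benzyloxy-2-[2,4-bis(benzyloxy)phenyl]-5-hydroxy-4-oxo-4H-chromen-6-yl}-N-methoxy-N-methylpropanamide | CON(C)C(=O)CCc1c(OCc2ccccc2)cc2oc(-c3ccc(OCc4ccccc4)cc3OCc3ccccc3)cc(=O)c2c1O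
F2 | step 5 | racemic 5-benzyloxy-8-{3-[2,4-bis(benzyloxy)phenyl]-3-hydroxypropanoyl}-7-hydroxychroman-2-one | O=C(CC(O)c1ccc(OCc2ccccc2)cc1OCc1ccccc1)c1c(O)cc(OCc2ccccc2)c2CCC(=O)Oc12
F0 | step 6 | none | none
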